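**Plan** (chain numbered C1 = ketone carbon to C16 = methyl; ring C1' = acyl-bearing carbon)

1. Feature: the single benzene ring carries the C1 ketone carbon at C1' and a phenolic oxygen on the adjacent C2'. The oxygens at C4' and C6' complete a 1,3,5-trioxygenated pattern, which is what a carboxylic acid leaves when it adds across a 3,5-dioxygenated benzyne.
2. Cuts: first the three O–benzyl bonds of a fully masked precursor. Next, C1'–C1 and C2'–O together (aryne plus C16 acid), then C11–C12 of the chain (C11 Grignard reagent plus C5 epoxide).
3. Forward: C11–C12 is joined first, the alkene end is raised to the acid, the acid is inserted into the aryne, and one hydrogenolysis unmasks everything. No ring is built; the benzene ring is bought as 3,5-bis(benzyloxy)phenol.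
4. Stereochemistry: C13 (S) comes from (S)-1,2-epoxypentane, which is opened at its CH2 carbon. The C13–O bond is never broken afterwards.
5. Benzyl masks all three hydroxyl groups, because methyl ethers ortho and para to the ketone would need forcing BBr3 treatment, which endangers the secondary C13–O bond.

Key step: step 8

Assumption: 3,5-bis(benzyloxy)phenol, 11-bromoundec-1-ene and enantiopure (S)-1,2-epoxypentane are taken as catalogue compounds.

**Route**

Step 1
Reactants: 1 3,5-bis(benzyloxy)phenol
Product: 2 3,5-bis(benzyloxy)phenyl isopropylcarbamate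
Conditions: i-PrNCO, Et3N (cat.), CH2Cl2, rt
Reagents that add atoms: isopropyl isocyanate, CC(C)N=C=O
Why: Base-catalysed addition of a phenol to an isocyanate (carbamoylation) should install a strong oxygen-based directing group that mild base can later expel.

Step 2
Reactants: 2 3,5-bis(benzyloxy)phenyl isopropylcarbamate
Product: 6 3,5-bis(benzyloxy)-2-(trimethylsilyl)phenyl isopropylcarbamate, via N-silyl carbamate 3 (not isolated), via aryllithium 4 (not isolated), via doubly silylated carbamate 5 (not isolated)
Conditions: TBSOTf, TMEDA, Et2O, 0 °C → rt; n-BuLi, TMEDA, −78 °C; TMSCl, −78 °C → rt; aq. NaHSO4 (brief)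
Reagents that add atoms: chlorotrimethylsilane, C[Si](C)(C)Cl
Why: In this directed ortho-metalation, transient N-silylation masks the N–H, the carbamate and the neighbouring benzyloxy oxygen together steer n-BuLi to C2 rather than to C4 or a benzylic CH2, TMSCl traps the aryllithium, and the work-up hydrolyses only the labile N–Si bond.

Step 3
Reactants: 6 3,5-bis(benzyloxy)-2-(trimethylsilyl)phenyl isopropylcarbamate
Product: 8 3,5-bis(benzyloxy)-2-(trimethylsilyl)phenyl trifluoromethanesulfonate, via silylphenol 7 (not isolated)
Conditions: DBU, Et2NH, MeCN, 40 °C; then PhNTf2, MeCN, rt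
Reagents that add atoms: N-phenylbis(trifluoromethanesulfonimide), O=S(=O)(N(c1ccccc1)S(=O)(=O)C(F)(F)F)C(F)(F)F
Why: E1cB cleavage of the N-monosubstituted carbamate (DBU removes the N–H, and Et2NH scavenges the departing isopropyl isocyanate) should free the phenoxide without acid, sparing the aryl–silicon bond, and PhNTf2 then triflates it in the same pot.

Step 4
Reactants: 9 11-bromoundec-1-ene; 10 (S)-1,2-epoxypentane
Product: 12 (S)-hexadec-15-en-4-ol, via undec-10-enylmagnesium bromide 11 (not isolated)
Conditions: Mg, THF, rt → 40 °C; CuI (10 mol %), then 10, THF, −30 → 0 °C; aq. NH4Cl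
Reagents that add atoms: none
Why: Copper-catalysed SN2 opening of a terminal epoxide by a primary Grignard reagent occurs only at the unsubstituted carbon, so the C–O bond of the stereocentre is untouched and the S configuration of 10 becomes that of C13.

Step 5
Reactants: 12 (S)-hexadec-15-en-4-ol
Product: 13 (S)-13-(benzyloxy)hexadec-1-ene
Conditions: NaH, BnBr, n-Bu4NI (cat.), THF/DMF, 0 °C → rt
Reagents that add atoms: benzyl bromide, BrCc1ccccc1
Why: Williamson ether synthesis alkylates the oxygen without breaking the C13–O bond, and the benzyl ether should withstand the borane, the oxoammonium oxidant, hot fluoride and the aryne.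

Step 6
Reactants: 13 (S)-13-(benzyloxy)hexadec-1-ene
Product: 15 (S)-13-(benzyloxy)hexadecan-1-ol, via B-alkyl-9-BBN adduct 14 (not isolated)
Conditions: 9-BBN, THF, 0 °C → rt; then NaOH, H2O2, 0 °C → rt
Reagents that add atoms: hydrogen peroxide, OO
Why: In this hydroboration–oxidation the bulky borane adds anti-Markovnikov to the monosubstituted alkene and alkaline peroxide replaces boron by hydroxyl, conditions that leave the benzyl ether unchanged.

Step 7
Reactants: 15 (S)-13-(benzyloxy)hexadecan-1-ol
Product: 17 (S)-13-(benzyloxy)hexadecanoic acid, via aldehyde 16 (not isolated)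
Conditions: TEMPO (2,2,6,6-tetramethylpiperidine-1-oxyl, cat.), PhI(OAc)2 (2.2 equiv), CH2Cl2/H2O, rt
Reagents that add atoms: water, O
Why: Oxoammonium-mediated oxidation in the presence of water carries the primary alcohol through the aldehyde hydrate to the acid without touching the benzyl ether or the remote stereocentre.

Step 8
Reactants: 8 3,5-bis(benzyloxy)-2-(trimethylsilyl)phenyl trifluoromethanesulfonate; 17 (S)-13-(benzyloxy)hexadecanoic acid
Product: 21 (S)-13-(benzyloxy)-1-[2,4-bis(benzyloxy)-6-hydroxyphenyl]hexadecan-1-one, via caesium carboxylate 18 (not isolated), via aryne 19 (not isolated), via aryl anion 20 (not isolated)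
Conditions: 8 (1.5 equiv), CsF (4 equiv), THF (ca. 0.02 M), 125 °C, sealed tube; aq. NH4Cl
Reagents that add atoms: none
Why: Fluoride removes the silyl group of 8 with loss of triflate and so releases aryne 19 slowly, while further CsF converts acid 17 into carboxylate 18, whose oxygen adds to the aryne to give aryl anion 20. The carbanion of 20 lies ortho to the new ester and attacks its carbonyl carbon through a four-membered transition state; collapse of the adduct delivers the ketone and a phenoxide that takes back the proton given up by the acid, so the C2'–O and C1'–C1 bonds arise in one operation. The closest known reaction type is this very one, the fluoride-induced insertion of arynes into the C–O bond of carboxylic acids to give ortho-hydroxyaryl ketones, which is mechanistically an anionic ortho-Fries acyl shift. No ring is closed (the four-membered array is only transient) and no stereocentre is made; C13 is remote and its benzyl ether is inert to both fluoride and the aryne. The step needs regioselectivity, and the benzyloxy group at C3 of 19 secures it: its inductive pull distorts the triple bond so that the nucleophile enters at the distal C1 and the charge builds up at C2 beside it, which seats the acyl group between two oxygens, the C5 benzyloxy group being too remote to overturn this. It also needs acyl transfer to outrun protonation of 20, which high dilution, the low solubility of CsF in THF and the high temperature favour, because the shift is intramolecular and the proton capture is not.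

Step 9
Reactants: 21 (S)-13-(benzyloxy)-1-[2,4-bis(benzyloxy)-6-hydroxyphenyl]hexadecan-1-one
Product: 22 (S)-13-hydroxy-1-(2,4,6-trihydroxyphenyl)hexadecan-1-one
Conditions: H2 (1 atm), 10% Pd/C, EtOAc/EtOH, rt
Reagents that add atoms: none
Why: Catalytic hydrogenolysis cleaves all three benzyl ethers at their benzylic C–O bonds, so the C13–O bond and its configuration stay intact, while the hydrogen-bonded, electron-rich aryl ketone should resist reduction at one atmosphere.

**Compound list**

1 | 3,5-bis(benzyloxy)phenol | Oc1cc(OCc2ccccc2)cc(OCc2ccccc2)c1 | starting material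
2 | 3,5-bis(benzyloxy)phenyl isopropylcarbamate | CC(C)NC(=O)Oc1cc(OCc2ccccc2)cc(OCc2ccccc2)c1 | intermediate
3 | 3,5-bis(benzyloxy)phenyl N-(tert-butyldimethylsilyl)-N-isopropylcarbamate | CC(C)N([Si](C)(C)C(C)(C)C)C(=O)Oc1cc(OCc2ccccc2)cc(OCc2ccccc2)c1 | intermediate
4 | 3,5-bis(benzyloxy)-2-lithiophenyl N-(tert-butyldimethylsilyl)-N-isopropylcarbamate | CC(C)N([Si](C)(C)C(C)(C)C)C(=O)Oc1cc(OCc2ccccc2)cc(OCc2ccccc2)c1[Li] | intermediate
5 | 3,5-bis(benzyloxy)-2-(trimethylsilyl)phenyl N-(tert-butyldimethylsilyl)-N-isopropylcarbamate | CC(C)N([Si](C)(C)C(C)(C)C)C(=O)Oc1cc(OCc2ccccc2)cc(OCc2ccccc2)c1[Si](C)(C)C | intermediate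
6 | 3,5-bis(benzyloxy)-2-(trimethylsilyl)phenyl isopropylcarbamate | CC(C)NC(=O)Oc1cc(OCc2ccccc2)cc(OCc2ccccc2)c1[Si](C)(C)C | intermediate
7 | 3,5-bis(benzyloxy)-2-(trimethylsilyl)phenol (present in the flask as its DBU salt) | Oc1cc(OCc2ccccc2)cc(OCc2ccccc2)c1[Si](C)(C)C | intermediate
8 | 3,5-bis(benzyloxy)-2-(trimethylsilyl)phenyl trifluoromethanesulfonate | FC(F)(F)S(=O)(=O)Oc1cc(OCc2ccccc2)cc(OCc2ccccc2)c1[Si](C)(C)C | intermediate
9 | 11-bromoundec-1-ene | C=CCCCCCCCCCBr | starting material
10 | (S)-1,2-epoxypentane, i.e. (S)-2-propyloxirane | CCC[C@H]1CO1 | starting material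
11 | undec-10-enylmagnesium bromide | C=CCCCCCCCCC[Mg]Br | intermediate
12 | (S)-hexadec-15-en-4-ol | CCC[C@H](O)CCCCCCCCCCC=C | intermediate
13 | (S)-13-(benzyloxy)hexadec-1-ene | CCC[C@H](OCc1ccccc1)CCCCCCCCCCC=C | intermediate
14 | (S)-9-[13-(benzyloxy)hexadecyl]-9-borabicyclo[3.3.1]nonane | CCC[C@H](OCc1ccccc1)CCCCCCCCCCCCB1C2CCCC1CCC2 | intermediate
15 | (S)-13-(benzyloxy)hexadecan-1-ol | CCC[C@H](OCc1ccccc1)CCCCCCCCCCCCO | intermediate
16 | (S)-13-(benzyloxy)hexadecanal | CCC[C@H](OCc1ccccc1)CCCCCCCCCCCC=O | intermediate
17 | (S)-13-(benzyloxy)hexadecanoic acid | CCC[C@H](OCc1ccccc1)CCCCCCCCCCCC(=O)O | intermediate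
18 | caesium (S)-13-(benzyloxy)hexadecanoate | CCC[C@H](OCc1ccccc1)CCCCCCCCCCCC(=O)[O-].[Cs+] | intermediate
19 | 3,5-bis(benzyloxy)benzyne (1,2-didehydrobenzene with benzyloxy groups at C3 and C5) | C1#CC(OCc2ccccc2)=CC(OCc2ccccc2)=C1 | intermediate
20 | caesium salt of the C2 carbanion of 3,5-bis(benzyloxy)phenyl (S)-13-(benzyloxy)hexadecanoate | CCC[C@H](OCc1ccccc1)CCCCCCCCCCCC(=O)Oc1cc(OCc2ccccc2)cc(OCc2ccccc2)[c-]1.[Cs+] | intermediate
21 | (S)-13-(benzyloxy)-1-[2,4-bis(benzyloxy)-6-hydroxyphenyl]hexadecan-1-one | CCC[C@H](OCc1ccccc1)CCCCCCCCCCCC(=O)c1c(O)cc(OCc2ccccc2)cc1OCc1ccccc1 | intermediate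
22 | (S)-13-hydroxy-1-(2,4,6-trihydroxyphenyl)hexadecan-1-one (CNP0242597.1) | CCC[C@H](O)CCCCCCCCCCCC(=O)c1c(O)cc(O)cc1O | target

**Step count**

Total steps: 9. Longest linear sequence: 6 (steps 4–9, from 9 and 10). The aryne branch contributes steps 1–3 and joins at step 8.

**Steps most likely to fail**

**Step 8.** The aryl anion may be protonated before it takes the acyl group, so that the sequence stops at plain O-arylation. The product phenoxide may also be arylated by surplus aryne. The fallback generates the same ortho-metallated aryl ester without an aryne and in a proton-free medium, and it sets out from 1 and 17.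
- Phenol 1 would be iodinated beside the hydroxyl group (NIS, CH2Cl2, low temperature, removal of any para isomer by chromatography) to give 3,5-bis(benzyloxy)-2-iodophenol F1.
- Steglich esterification with acid 17 (EDC·HCl, 4-(dimethylamino)pyridine, CH2Cl2) would give 3,5-bis(benzyloxy)-2-iodophenyl (S)-13-(benzyloxy)hexadecanoate F2.
- Iodine–lithium exchange (n-BuLi, THF/Et2O, −100 °C) would trigger the known anionic ortho-Fries acyl shift. After aqueous work-up the route is rejoined at 21.

**Step 2.** Deprotonation may compete at a benzylic CH2 (followed by Wittig rearrangement) or at C4 between the two ether oxygens. The very electron-rich ring may also lose its silyl group by ipso-protonation during the acidic work-up. The fallback replaces deprotonation by halogen–metal exchange; it sets out from 1 and bypasses steps 1–3.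
- NBS in CH2Cl2 at −78 °C would give 3,5-bis(benzyloxy)-2-bromophenol F3.
- Hexamethyldisilazane in refluxing THF would give [3,5-bis(benzyloxy)-2-bromophenoxy]trimethylsilane F4.
- Bromine–lithium exchange with n-BuLi in THF at −78 °C, followed at once by O→C silyl migration (retro-Brook rearrangement), would give lithium 3,5-bis(benzyloxy)-2-(trimethylsilyl)phenoxide F5.
- Tf2O traps F5 in the same flask, and the route is rejoined at 8.

**Step 9.** Cleavage of the unactivated secondary alkyl benzyl ether may be sluggish, and over-reduction of the aryl ketone may set in on prolonged exposure to hydrogen. The fallback drops hydrogenation in favour of Lewis-acid ether cleavage with a cation scavenger. It sets out from 21: BCl3 and pentamethylbenzene in CH2Cl2 at −78 °C, then a methanol quench. The benzylic C–O bonds ionise and the scavenger captures the benzyl cations. The C13–O bond survives as a borate until work-up, and the route is rejoined at 22.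

**Further compounds**

F1 | step 8 | 3,5-bis(benzyloxy)-2-iodophenol | Oc1cc(OCc2ccccc2)cc(OCc2ccccc2)c1I
F2 | step 8 | 3,5-bis(benzyloxy)-2-iodophenyl (S)-13-(benzyloxy)hexadecanoate | CCC[C@H](OCc1ccccc1)CCCCCCCCCCCC(=O)Oc1cc(OCc2ccccc2)cc(OCc2ccccc2)c1I
F3 | step 2 | 3,5-bis(benzyloxy)-2-bromophenol | Oc1cc(OCc2ccccc2)cc(OCc2ccccc2)c1Br
F4 | step 2 | [3,5-bis(benzyloxy)-2-bromophenoxy]trimethylsilane | C[Si](C)(C)Oc1cc(OCc2ccccc2)cc(OCc2ccccc2)c1Br
F5 | step 2 | lithium 3,5-bis(benzyloxy)-2-(trimethylsilyl)phenoxide | [Li+].[O-]c1cc(OCc2ccccc2)cc(OCc2ccccc2)c1[Si](C)(C)C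
F0 | step 9 | none | none
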